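**Retrosynthetic overview**

- Feature: ring A is a phloroglucinol in which C2, the carbon carrying the ether oxygen to ring B, lies between the hydroxylated carbons C1 and C3, with the third hydroxyl on C5. This C(OH)–C(OAr)–C(OH) triad is the pattern of a cyclised triketide with an oxygenated central carbon, so ring A is built last and de novo.
- Key disconnection: the ring A bonds C1–C6 and C3–C4. C1–C2–C3 come from a dimethyl 2-aryloxymalonate (aryl = per-O-methyl pentamer B–F) and C4–C5–C6 from dimethyl 3-oxoglutarate. The hindered A–O–B ether is made beforehand on sp3 carbon by O-alkylation of the ring B phenol with a halomalonate.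
- Pentamer: only two arenes are needed. Ullmann etherification followed by lithiation/oxidation at the position between two oxygens gives one dimer phenol (rings D–E, identical to rings B–C), which is used twice. Sterically controlled para C–H borylation of the terminal 2,6-dimethoxyphenoxy ring supplies the boronic acid for a Chan–Lam coupling (ring D) and later the free phenol (ring B).
- Ring order: rings F, E, D, C and B are purchased arenes joined by ether bonds; ring A is the only ring formed (step 8). Ester hydrolysis with double decarboxylation and global demethylation finish the route.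

Key step: step 8

Remark: the target has no stereocentres. The thirteen hydroxyls of rings B to F are carried as methyl ethers. Dimethyl chloromalonate is used as the halomalonate, because a bromomalonate can transfer bromine to an electron-rich phenoxide; the aryloxymalonate obtained is the same. "Ar(B–F)" below means the per-O-methyl pentamer aryl group of compound 12, attached through ring B C1.

**Route**

Step 1
Reactants: 1 5-bromo-1,2,3-trimethoxybenzene; 2 2,6-dimethoxyphenol
Product: 3 5-(2,6-dimethoxyphenoxy)-1,2,3-trimethoxybenzene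
Conditions: CuI (10 mol %), picolinic acid (20 mol %), K3PO4, DMSO, 100 °C, argon
Reagents that add atoms: none
Why: Ullmann-type copper-catalysed diaryl ether synthesis, in which a doubly ortho-substituted phenol is an acceptable nucleophile as long as the aryl bromide carries no ortho substituent, as here.

Step 2
Reactants: 3 5-(2,6-dimethoxyphenoxy)-1,2,3-trimethoxybenzene
Product: 6 6-(2,6-dimethoxyphenoxy)-2,3,4-trimethoxyphenol, via aryllithium 4 (not isolated), via dimethyl arylboronate 5 (not isolated)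
Conditions: n-BuLi, THF, 0 °C; B(OMe)3, −78 to 25 °C; 30% H2O2, AcOH, 0 °C
Reagents that add atoms: hydrogen peroxide, OO (n-butyllithium, [Li]CCCC, and trimethyl borate, COB(OC)OC, supply atoms only to intermediates 4 and 5)
Why: Directed ortho-metalation should occur at the one kind of C–H flanked by two oxygen substituents (between the aryloxy and a methoxy group of the trimethoxyphenyl ring; the two such positions are equivalent), and borylation followed by peroxide oxidation (1,2-aryl shift from boron to oxygen) turns the aryllithium into the phenol.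

Step 3
Reactants: 6 6-(2,6-dimethoxyphenoxy)-2,3,4-trimethoxyphenol; 1 5-bromo-1,2,3-trimethoxybenzene
Product: 7 1-(2,6-dimethoxyphenoxy)-3,4,5-trimethoxy-2-(3,4,5-trimethoxyphenoxy)benzene
Conditions: CuI (10 mol %), picolinic acid (20 mol %), K3PO4, DMSO, 100 °C, argon
Reagents that add atoms: none
Why: Ullmann-type diaryl ether synthesis again pairs the hindered phenol (ring E oxygen) with the unhindered aryl bromide (ring F), the polarity that copper catalysis tolerates best.

Step 4
Reactants: 7 1-(2,6-dimethoxyphenoxy)-3,4,5-trimethoxy-2-(3,4,5-trimethoxyphenoxy)benzene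
Product: 9 {3,5-dimethoxy-4-[3,4,5-trimethoxy-2-(3,4,5-trimethoxyphenoxy)phenoxy]phenyl}boronic acid, via pinacol boronate 8 (not isolated)
Conditions: [Ir(OMe)(cod)]2 (1.5 mol %), 4,4'-di-tert-butyl-2,2'-bipyridine (3 mol %), B2pin2, THF, 80 °C; then NaIO4, aq NH4OAc, acetone/H2O, 25 °C
Reagents that add atoms: bis(pinacolato)diboron, CC1(C)OB(OC1(C)C)B1OC(C)(C)C(C)(C)O1; water, O
Why: Iridium-catalysed aromatic C–H borylation is sterically controlled, and the only C–H in 7 without an ortho substituent is the one para to the ether oxygen on the 2,6-dimethoxyphenoxy ring (every other aryl C–H lies between two oxygen substituents or next to a methoxy group); periodate then cleaves the pinacol ester to the boronic acid.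

Step 5
Reactants: 9 trimer boronic acid (rings D–E–F); 6 6-(2,6-dimethoxyphenoxy)-2,3,4-trimethoxyphenol
Product: 10 1-(2,6-dimethoxyphenoxy)-2-{3,5-dimethoxy-4-[3,4,5-trimethoxy-2-(3,4,5-trimethoxyphenoxy)phenoxy]phenoxy}-3,4,5-trimethoxybenzene (per-O-methyl pentamer B–F with hydrogen at ring B C1)
Conditions: Cu(OAc)2 (2 equiv), pyridine, 4 Å molecular sieves, CH2Cl2, dry air, 25 °C
Reagents that add atoms: none
Why: Chan–Lam oxidative C–O coupling should join the ortho-unsubstituted arylboronic acid to the doubly ortho-substituted phenol at room temperature, a combination this coupling is known to accept, and no halide is present that could cross-react.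

Step 6
Reactants: 10 per-O-methyl pentamer B–F with hydrogen at ring B C1
Product: 12 4-(2-{3,5-dimethoxy-4-[3,4,5-trimethoxy-2-(3,4,5-trimethoxyphenoxy)phenoxy]phenoxy}-3,4,5-trimethoxyphenoxy)-3,5-dimethoxyphenol (pentamer phenol Ar(B–F)–OH), via pinacol boronate 11 (not isolated)
Conditions: [Ir(OMe)(cod)]2 (1.5 mol %), 4,4'-di-tert-butyl-2,2'-bipyridine (3 mol %), B2pin2, THF, 80 °C; then 30% H2O2, aq NaOH, 0 °C, argon; aq HCl
Reagents that add atoms: hydrogen peroxide, OO (bis(pinacolato)diboron, CC1(C)OB(OC1(C)C)B1OC(C)(C)C(C)(C)O1, supplies boron only to intermediate 11)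
Why: The same sterically controlled C–H borylation should again pick the single unflanked C–H, now para on ring B, and alkaline peroxide oxidation of the boronate (aryl migration from boron to oxygen) delivers the ring B C1 phenol.

Step 7
Reactants: 12 pentamer phenol Ar(B–F)–OH; 13 dimethyl chloromalonate
Product: 14 dimethyl 2-[Ar(B–F)-oxy]malonate
Conditions: K2CO3, acetone, 56 °C
Reagents that add atoms: none
Why: Williamson O-alkylation (SN2) of an unhindered phenoxide with an alpha-halomalonate is routine and creates the future A–O–B ether on sp3 carbon, avoiding any aryl coupling at a doubly ortho-substituted position.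

Step 8
Reactants: 14 dimethyl 2-[Ar(B–F)-oxy]malonate; 15 dimethyl 3-oxoglutarate
Product: 17 dimethyl 2,4,6-trihydroxy-5-[Ar(B–F)-oxy]isophthalate, via open-chain Claisen adduct 16 (not isolated)
Conditions: 15 (3 equiv), NaOMe (3 equiv), MeOH, 25 °C; then 14, toluene, 110 °C with distillation of MeOH; 1 M HCl
Reagents that add atoms: none
Why: The sodium enolate of 15 attacks one ester carbonyl of 14 (intermolecular Claisen condensation) to give the open-chain 2-acyl-3-oxoglutarate 16, whose remaining CH2CO2Me carbon then attacks the second malonate ester in a Dieckmann condensation, a 6-exo-trig acyl substitution that closes ring A as a cyclohexane-1,3,5-trione; its enolisation to the arene phenoxide is irreversible under the conditions and pulls both reversible acylations forward. The closest known reaction is the classical alkoxide-mediated condensation of malonic esters with acetonedicarboxylic esters to 2,4,6-trihydroxyisophthalates, the laboratory counterpart of a triketide cyclisation. No stereocentre is formed. The step needs C,C-diacylation to win over C,O-closure to a 4-hydroxy-2-pyranone and over self-condensation of 15: methoxide with methyl esters throughout keeps every acyl transfer reversible and degenerate, so a pyranone is reopened and funnelled to the arene, and holding 15 as its enolate leaves little free ketone for self-aldol reaction. Because the malonate carbon of 14 already carries the aryl–oxygen bond, it can only become the central carbon of the C(OH)–C(OAr)–C(OH) triad, and adducts in which that carbon acts as the nucleophile are quaternary, cannot aromatise as such and revert by retro-Claisen cleavage.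

Step 9
Reactants: 17 dimethyl 2,4,6-trihydroxy-5-[Ar(B–F)-oxy]isophthalate
Product: 19 2-[Ar(B–F)-oxy]benzene-1,3,5-triol, via trihydroxyisophthalic diacid 18 (not isolated)
Conditions: aq KOH, MeOH, 70 °C, argon; then HCl to pH 1, 80 °C
Reagents that add atoms: none
Why: Saponification gives a phloroglucinol dicarboxylic acid that is a vinylogous beta-keto acid through its keto tautomer and should lose both carboxyl groups on warming in acid, as phloroglucinol carboxylic acids do, while the aryl ethers are inert.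

Step 10
Reactants: 19 2-[Ar(B–F)-oxy]benzene-1,3,5-triol
Product: 20 target hexamer CNP0114537.0 (sixteen free hydroxyls)
Conditions: BBr3 (40 equiv), CH2Cl2, −78 to 25 °C; MeOH then H2O, argon
Reagents that add atoms: none
Why: Lewis-acid cleavage of aryl methyl ethers with BBr3 (bromide attack on the O-methyl of the borane complex) should remove all thirteen methyl groups, whereas diaryl ether oxygens offer no sp3 carbon for bromide attack and remain.

**Compound list**

1 | 5-bromo-1,2,3-trimethoxybenzene | COc1cc(Br)cc(OC)c1OC | starting material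
2 | 2,6-dimethoxyphenol | COc1cccc(OC)c1O | starting material
3 | 5-(2,6-dimethoxyphenoxy)-1,2,3-trimethoxybenzene | COc1cccc(OC)c1Oc1cc(OC)c(OC)c(OC)c1 | intermediate
4 | [6-(2,6-dimethoxyphenoxy)-2,3,4-trimethoxyphenyl]lithium | [Li]c1c(OC)c(OC)c(OC)cc1Oc1c(OC)cccc1OC | intermediate
5 | dimethyl [6-(2,6-dimethoxyphenoxy)-2,3,4-trimethoxyphenyl]boronate | COB(OC)c1c(OC)c(OC)c(OC)cc1Oc1c(OC)cccc1OC | intermediate
6 | 6-(2,6-dimethoxyphenoxy)-2,3,4-trimethoxyphenol (dimer phenol) | COc1cccc(OC)c1Oc1cc(OC)c(OC)c(OC)c1O | intermediate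
7 | 1-(2,6-dimethoxyphenoxy)-3,4,5-trimethoxy-2-(3,4,5-trimethoxyphenoxy)benzene (trimer D–E–F) | COc1cccc(OC)c1Oc1cc(OC)c(OC)c(OC)c1Oc1cc(OC)c(OC)c(OC)c1 | intermediate
8 | 2-{3,5-dimethoxy-4-[3,4,5-trimethoxy-2-(3,4,5-trimethoxyphenoxy)phenoxy]phenyl}-4,4,5,5-tetramethyl-1,3,2-dioxaborolane | CC1(C)OB(OC1(C)C)c1cc(OC)c(Oc2cc(OC)c(OC)c(OC)c2Oc2cc(OC)c(OC)c(OC)c2)c(OC)c1 | intermediate
9 | {3,5-dimethoxy-4-[3,4,5-trimethoxy-2-(3,4,5-trimethoxyphenoxy)phenoxy]phenyl}boronic acid | OB(O)c1cc(OC)c(Oc2cc(OC)c(OC)c(OC)c2Oc2cc(OC)c(OC)c(OC)c2)c(OC)c1 | intermediate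
10 | 1-(2,6-dimethoxyphenoxy)-2-{3,5-dimethoxy-4-[3,4,5-trimethoxy-2-(3,4,5-trimethoxyphenoxy)phenoxy]phenoxy}-3,4,5-trimethoxybenzene | COc1cccc(OC)c1Oc1cc(OC)c(OC)c(OC)c1Oc1cc(OC)c(Oc2cc(OC)c(OC)c(OC)c2Oc2cc(OC)c(OC)c(OC)c2)c(OC)c1 | intermediate
11 | pinacol boronate of 10 at ring B C1 (para to the ether oxygen of ring B) | CC1(C)OB(OC1(C)C)c1cc(OC)c(Oc2cc(OC)c(OC)c(OC)c2Oc2cc(OC)c(Oc3cc(OC)c(OC)c(OC)c3Oc3cc(OC)c(OC)c(OC)c3)c(OC)c2)c(OC)c1 | intermediate
12 | 4-(2-{3,5-dimethoxy-4-[3,4,5-trimethoxy-2-(3,4,5-trimethoxyphenoxy)phenoxy]phenoxy}-3,4,5-trimethoxyphenoxy)-3,5-dimethoxyphenol | Oc1cc(OC)c(Oc2cc(OC)c(OC)c(OC)c2Oc2cc(OC)c(Oc3cc(OC)c(OC)c(OC)c3Oc3cc(OC)c(OC)c(OC)c3)c(OC)c2)c(OC)c1 | intermediate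
13 | dimethyl chloromalonate | COC(=O)C(Cl)C(=O)OC | starting material
14 | dimethyl 2-[Ar(B–F)-oxy]malonate | COC(=O)C(C(=O)OC)Oc1cc(OC)c(Oc2cc(OC)c(OC)c(OC)c2Oc2cc(OC)c(Oc3cc(OC)c(OC)c(OC)c3Oc3cc(OC)c(OC)c(OC)c3)c(OC)c2)c(OC)c1 | intermediate
15 | dimethyl 3-oxoglutarate | COC(=O)CC(=O)CC(=O)OC | starting material
16 | dimethyl 2-{2-[Ar(B–F)-oxy]-3-methoxy-3-oxopropanoyl}-3-oxopentanedioate | COC(=O)CC(=O)C(C(=O)OC)C(=O)C(C(=O)OC)Oc1cc(OC)c(Oc2cc(OC)c(OC)c(OC)c2Oc2cc(OC)c(Oc3cc(OC)c(OC)c(OC)c3Oc3cc(OC)c(OC)c(OC)c3)c(OC)c2)c(OC)c1 | intermediate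
17 | dimethyl 2,4,6-trihydroxy-5-[Ar(B–F)-oxy]isophthalate | COC(=O)c1c(O)c(C(=O)OC)c(O)c(Oc2cc(OC)c(Oc3cc(OC)c(OC)c(OC)c3Oc3cc(OC)c(Oc4cc(OC)c(OC)c(OC)c4Oc4cc(OC)c(OC)c(OC)c4)c(OC)c3)c(OC)c2)c1O | intermediate
18 | 2,4,6-trihydroxy-5-[Ar(B–F)-oxy]isophthalic acid | OC(=O)c1c(O)c(C(=O)O)c(O)c(Oc2cc(OC)c(Oc3cc(OC)c(OC)c(OC)c3Oc3cc(OC)c(Oc4cc(OC)c(OC)c(OC)c4Oc4cc(OC)c(OC)c(OC)c4)c(OC)c3)c(OC)c2)c1O | intermediate
19 | 2-[Ar(B–F)-oxy]benzene-1,3,5-triol (trideca-O-methyl ether of the target) | Oc1cc(O)c(Oc2cc(OC)c(Oc3cc(OC)c(OC)c(OC)c3Oc3cc(OC)c(Oc4cc(OC)c(OC)c(OC)c4Oc4cc(OC)c(OC)c(OC)c4)c(OC)c3)c(OC)c2)c(O)c1 | intermediate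
20 | CNP0114537.0 | Oc1cc(O)c(Oc2cc(O)c(Oc3cc(O)c(O)c(O)c3Oc3cc(O)c(Oc4cc(O)c(O)c(O)c4Oc4cc(O)c(O)c(O)c4)c(O)c3)c(O)c2)c(O)c1 | target

**Step count and risks**

Total steps: 10. Longest linear sequence: 10 steps (from 1 and 2 to 20); the dimer phenol 6 is made once and used in steps 3 and 5.

Steps most likely to fail:

1. Step 8 (ring A annulation). What may go wrong: the aryloxymalonate is drained into its own unreactive enolate while the oxoglutarate enolate self-condenses, so that acyl transfer to 14 never competes and 14 is recovered. Fallback, which replaces ring synthesis by aryl–oxygen coupling, sets out from 10 and returns to the route at 20: 10 is borylated as in step 6 to the pinacol boronate 11, which NaIO4/aq NH4OAc cleaves to the pentamer boronic acid F1. Chan–Lam coupling of F1 with commercial 2,4,6-trimethoxyphenol (COc1cc(OC)c(O)c(OC)c1; Cu(OAc)2, pyridine, 4 Å molecular sieves, CH2Cl2, air) would give the per-O-methyl hexamer F2, and BBr3 in CH2Cl2 would cleave its sixteen methyl ethers to give 20.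

2. Step 5 (Chan–Lam coupling of the two large fragments). What may go wrong: protodeboronation and oxidative homocoupling of 9 outrun the slow C–O bond formation with the doubly ortho-substituted phenol 6. Fallback, which replaces oxidative copper coupling by palladium-catalysed C–O coupling, sets out from 9 and returns at 10: 9 is oxidised with H2O2/NaOH to the trimer phenol F3, which Tf2O/pyridine converts into the trimer aryl triflate F4. F4 is coupled with 6 using Pd(OAc)2, 2-di-tert-butylphosphino-2',4',6'-triisopropylbiphenyl and K3PO4 in toluene at 100 °C to give 10.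

3. Step 10 (thirteen-fold demethylation). What may go wrong: incomplete ether cleavage together with oxidative degradation of the free polyphenol during aqueous work-up and chromatography. Fallback, a derivatise–purify–release sequence, sets out from 19 and returns at 20: the crude product of the BBr3 treatment is acetylated directly (Ac2O, pyridine, DMAP) to the hexadecaacetate F5, which is purified on silica where under-cleaved material separates. Degassed HCl in MeOH at 25 °C then removes the acetates to give 20.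

**Further compounds**

F1 | step 8 | {4-(2-{3,5-dimethoxy-4-[3,4,5-trimethoxy-2-(3,4,5-trimethoxyphenoxy)phenoxy]phenoxy}-3,4,5-trimethoxyphenoxy)-3,5-dimethoxyphenyl}boronic acid (pentamer boronic acid) | OB(O)c1cc(OC)c(Oc2cc(OC)c(OC)c(OC)c2Oc2cc(OC)c(Oc3cc(OC)c(OC)c(OC)c3Oc3cc(OC)c(OC)c(OC)c3)c(OC)c2)c(OC)c1
F2 | step 8 | hexadeca-O-methyl ether of the target (per-O-methyl hexamer) | COc1cc(OC)c(Oc2cc(OC)c(Oc3cc(OC)c(OC)c(OC)c3Oc3cc(OC)c(Oc4cc(OC)c(OC)c(OC)c4Oc4cc(OC)c(OC)c(OC)c4)c(OC)c3)c(OC)c2)c(OC)c1
F3 | step 5 | 3,5-dimethoxy-4-[3,4,5-trimethoxy-2-(3,4,5-trimethoxyphenoxy)phenoxy]phenol (trimer phenol) | Oc1cc(OC)c(Oc2cc(OC)c(OC)c(OC)c2Oc2cc(OC)c(OC)c(OC)c2)c(OC)c1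
F4 | step 5 | 3,5-dimethoxy-4-[3,4,5-trimethoxy-2-(3,4,5-trimethoxyphenoxy)phenoxy]phenyl trifluoromethanesulfonate (trimer aryl triflate) | FC(F)(F)S(=O)(=O)Oc1cc(OC)c(Oc2cc(OC)c(OC)c(OC)c2Oc2cc(OC)c(OC)c(OC)c2)c(OC)c1
F5 | step 10 | hexadecaacetate of the target | CC(=O)Oc1cc(OC(C)=O)c(Oc2cc(OC(C)=O)c(Oc3cc(OC(C)=O)c(OC(C)=O)c(OC(C)=O)c3Oc3cc(OC(C)=O)c(Oc4cc(OC(C)=O)c(OC(C)=O)c(OC(C)=O)c4Oc4cc(OC(C)=O)c(OC(C)=O)c(OC(C)=O)c4)c(OC(C)=O)c3)c(OC(C)=O)c2)c(OC(C)=O)c1
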